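**Compound numbering used throughout:** 1 acid, 2 acid chloride, 3 carboxamide, 4 ethyl chlorooxoacetate, 5 N-oxalyl pyrrole, 6 hydroxy lactam, 7 ketimine, 8 tert-butyl carbamate, 9 aminal ester, 10 cyclopropanol, 11 bromomethyl acetate, 12 N-acetoxymethyl cyclopropanol, 13 ethylzinc cyclopropoxide, 14 zinc homoenolate, 15 Boc-amino ketone, 16 amino ketone, 17 cyanamide, 18 open guanidine ketone, 19 target.

## Analysis of the target

The target 19 (C11H11Br2N5O2) is a compact tetracycle. A 4,5-dibromopyrrole-2-carbonyl unit (ring A) is fused to a five-membered lactam (ring B), a piperidine (ring C) and a 2-aminoimidazoline (ring D). Rings B, C and D meet at one fully substituted carbon that carries three nitrogen atoms (pyrrole N, lactam N, guanidine N–H) and one carbon substituent, the carbinol carbon of ring C. The two stereocentres are adjacent: the triamino carbon is S and the carbinol carbon is R, which corresponds to ring D being cis-fused to ring C. The carbinol centre is a guanidine hemiaminal of a ketone; it forms reversibly and its configuration follows from the ring fusion, so only the triamino carbon needs absolute control. Sensitive groups are the hemiaminal and free guanidine, the two C–Br bonds (reduction, halogen–metal exchange, palladium), and the orthoamide-like carbon, which can ionise under acid or lose a nitrogen substituent from an N-anion. The difficulty is to build a quaternary N,N,N-carbon next to a ketone-level carbon as one enantiomer without functionality that must later be removed. The route rests on ring C: the carbinol carbon and the N–CH2 carbon of the lactam nitrogen are separated by two methylenes, a γ-amino ketone pattern that corresponds to a ketone homoenolate plus an N-methylene N-acyliminium ion.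

## Retrosynthetic reasoning

**19 ⇒ 16 + 17.** Ring D is cut at both guanidine C–N bonds, the hemiaminal N–C(OH) bond and the bond from the amidine carbon to the N–H on the triamino carbon. This reveals the α-amino ketone 16 and cyanamide 17. The hemiaminal is the product of a reversible addition and closes spontaneously once the guanidine exists (via 18). Placing this last keeps the most polar group out of all earlier steps.

**16 ⇒ 15.** The primary amine is traced to its tert-butyl carbamate. The carbamate nitrogen is the one introduced in the enantio-determining step, it survives organometallic steps as its N-anion, and it is removed by acid without touching the lactam, ketone or C–Br bonds.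

**15 ⇒ 12 (key disconnection).** Ring C is cut between the methylene β to the ketone and the N-bound methylene. Cutting the N–CH2 bond instead would need a γ-functionalised ketone chain made in extra steps. Cutting between the ketone and the triamino carbon would need an acyl anion adding to a crowded centre. The chosen cut gives two synthons that both hang from the same quaternary carbon: a ketone homoenolate, stored as the cyclopropanol of 12, and an N-methylene iminium ion, stored as the N-acetoxymethyl group. The forward reaction must open the cyclopropanol through 13 to the zinc homoenolate 14 and ionise the acetate. Ring C then arrives at the correct oxidation level with no redox correction.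

**12 ⇒ 10 + 11.** The N–CH2 bond is cut; forward, the lactam N–H of 10 is alkylated with 11. This comes after cyclopropanation because the acetate would not survive it.

**10 ⇒ 9.** Both new cyclopropane C–C bonds are removed, giving the ethyl ester 9; forward, a Kulinkovich reaction. The ester serves twice: it activates the ketimine in the preceding step and then becomes the latent ketone.

**9 ⇒ 7 + 8.** The bond between the triamino carbon and the carbamate nitrogen is cut. Forward, 8 adds to the planar cyclic N-acyl ketimine 7 under a chiral Brønsted acid. This is the only step where absolute configuration has to be controlled.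

**7 ⇒ 3 + 4.** The two C–N bonds of ring B at the ester-bearing carbon are cut (pyrrole N–C and lactam N=C). The acid chloride carbon of 4 already has the three-heteroatom oxidation level of the future triamino carbon, so acylation (5), ring closure (6) and dehydration give 7 without redox chemistry.

**3 ⇒ 1.** The primary amide comes from the commercial acid 1 through the acid chloride 2.

## Alternatives that were turned down

**Alternative 1: three nitrogens close onto a trithioorthoester.**
- Disconnection: all three C–N bonds of the triamino carbon and ring D are cut at once. This leads to the acyclic keto trithioorthoester A2 (chain from L-glutamic acid) and guanidine A3.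
- Forward key step: A3 condenses with the ketone of A2 while dimethyl(methylthio)sulfonium tetrafluoroborate removes the three methylthio groups in turn. The amide N, pyrrole N and guanidine N each capture a thionium ion, closing rings C, B and D to give the ester-bearing tetracycle A1.
- For: three rings, three C–N bonds and both stereocentres form in one flask, and sulfur carries the orthoester oxidation level. On bond economy this is stronger than the chosen route.
- Against: A1 carries a methyl ester on the ring-C carbon next to the lactam nitrogen. Removing it needs saponification and radical decarboxylation in the presence of a free guanidine, a hemiaminal and two C–Br bonds that are themselves prone to radical reduction. The configuration of the triamino carbon would have to be relayed from the epimerisable ester-bearing carbon across the lactam nitrogen. The order of the three N-captures is not programmed, and the sulfonium reagent can also sulfenylate the pyrrole.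
- Comparison: the chosen route closes the rings one at a time and is longer in ring-forming operations. In return a catalyst sets the configuration at a defined step, and nothing has to be excised at the end.

**Alternative 2: carbamate-tethered nitrene amination of the aminal C–H.**
- Disconnection: the bond from the triamino carbon to the ring-D nitrogen is traced to a C–H bond. The precursor A5 is the tricycle with an aminal C–H and a primary carbamate on the neighbouring secondary carbinol.
- Forward key step: Rh2(OAc)4 with PhI(OAc)2 and MgO turns the carbamate into a rhodium nitrene, which inserts into the aminal C–H with retention and gives the oxazolidinone-bridged tetracycle A4.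
- For: carbamate-to-oxazolidinone C–H amination is an established reaction class and is stereospecific, so the triamino carbon would follow from the carbinol centre. On precedent for the key step this alternative is stronger than the chosen route.
- Against: this C–H is flanked by an acylated nitrogen and a pyrrole nitrogen, whose lone pairs cannot stabilise the developing positive charge, so it is electronically deactivated. The ring CH2 on the other side of the carbinol competes for the same five-membered insertion. The oxidant can attack the pyrrole. A4 still needs oxazolidinone cleavage (basic hydrolysis next to a base-sensitive orthoamide carbon) and alcohol oxidation to reach 16. A5 itself needs ring C and a stereodefined carbinol built first.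
- Comparison: the chosen route delivers ring C directly as the ketone 15, two steps from the target.

**Alternative 3: aza-Achmatowicz conversion of a furan into ring C.**
- Disconnection: the N–CH2 bond of ring C and the ketone are traced to a 2-furyl group on the triamino carbon. The precursor A7 carries furan-2-yl, phthalimido and the lactam N–H.
- Forward key step: m-chloroperbenzoic acid oxidises the furan to a cis-enedione, and the lactam N–H captures the aldehyde to give the 6-hydroxy-2H-pyridin-3-one A6.
- For: the furan is a robust latent 1,4-dicarbonyl, the oxidative rearrangement is well precedented, and no organometallic reagent meets the C–Br bonds. In reliability of the ring-forming event it is at least as strong as the chosen step.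
- Against: A6 is over-functionalised. The C=C must be reduced without touching C–Br or the ketone. The hemiaminal hydroxyl (formed as both epimers) must be removed reductively beside a ketone. The phthalimide must be cleaved by hydrazine or an amine in the presence of that ketone. Only then can the guanidine be installed, at least four steps after the key step against two here. A lactam N–H is also a poorer trap than the sulfonamides and carbamates normally used, and A7 needs its own enantioselective construction.
- Comparison: the chosen route gives ring C at exactly the required oxidation level.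

Key step: step 6

The sense of induction of TRIP in step 3 is not asserted; whichever enantiomer delivers the (R)-aminal 9 is used.

## Route

Step 1
Reactants: 1 4,5-dibromo-1H-pyrrole-2-carboxylic acid
Product: 3 4,5-dibromo-1H-pyrrole-2-carboxamide, via acid chloride 2 (not isolated)
Conditions: (COCl)2, DMF (cat.), CH2Cl2, 0 °C → rt; evaporate; NH3 (0.5 M in 1,4-dioxane, excess), THF, 0 °C
Reagents that add atoms: ammonia, N
Why: Acid chloride formation and aminolysis; excess ammonia should consume the acyl chloride faster than the weakly nucleophilic pyrrole N–H can, and the C–Br bonds are inert.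

Step 2
Reactants: 3 4,5-dibromo-1H-pyrrole-2-carboxamide; 4 ethyl chlorooxoacetate
Product: 7 ethyl 5,6-dibromo-1-oxo-1H-pyrrolo[1,2-c]imidazole-3-carboxylate, via N-oxalyl pyrrole 5 (not isolated), via hydroxy lactam 6 (not isolated)
Conditions: LiN(SiMe3)2 (1.0 equiv), THF, −78 °C; 4 (1.05 equiv), −78 → 0 °C; then (CF3CO)2O, Et3N, 0 °C → rt; anhydrous filtration, used directly
Reagents that add atoms: none
Why: N-acylation of the lithium pyrrolide (the pyrrole N–H is far more acidic than the amide), ring–chain tautomerism of the 2-acyl carboxamide to the five-membered hydroxy lactam as in 2-acylbenzamides, and E1cB dehydration through the O-trifluoroacetate should give the cyclic N-acyl ketimine; the ketone-like N-acylpyrrole carbonyl should be attacked in preference to the ester.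

Step 3
Reactants: 7 ethyl 5,6-dibromo-1-oxo-1H-pyrrolo[1,2-c]imidazole-3-carboxylate; 8 tert-butyl carbamate
Product: 9 ethyl (3R)-5,6-dibromo-3-[(tert-butoxycarbonyl)amino]-1-oxo-2,3-dihydro-1H-pyrrolo[1,2-c]imidazole-3-carboxylate
Conditions: TRIP [3,3′-bis(2,4,6-triisopropylphenyl)-1,1′-binaphthyl-2,2′-diyl hydrogen phosphate] (10 mol%, the enantiomer that gives the (R)-aminal), 4 Å MS, toluene, −20 °C
Reagents that add atoms: none
Why: Chiral phosphoric acid-catalysed aza-addition of a carbamate N–H to an ester-activated cyclic N-acyl ketimine (N,N-aminal formation); the acid binds the ketimine nitrogen and, through P=O, the carbamate N–H, and the triisopropylphenyl groups leave open one face of the planar bicycle, chosen through the catalyst enantiomer to be the one giving the R centre; low temperature limits acid-catalysed reversal.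

Step 4
Reactants: 9 ethyl (3R)-5,6-dibromo-3-[(tert-butoxycarbonyl)amino]-1-oxo-2,3-dihydro-1H-pyrrolo[1,2-c]imidazole-3-carboxylate
Product: 10 tert-butyl N-[(3R)-5,6-dibromo-3-(1-hydroxycyclopropyl)-1-oxo-2,3-dihydro-1H-pyrrolo[1,2-c]imidazol-3-yl]carbamate
Conditions: EtMgBr (5 equiv, slow addition), Ti(OiPr)4 (0.3 equiv), THF, 0 °C → rt; aq. NH4Cl
Reagents that add atoms: ethylmagnesium bromide, CC[Mg]Br
Why: Kulinkovich cyclopropanation of the ethyl ester through a titanacyclopropane; the first two equivalents of Grignard reagent turn the lactam and carbamate N–H into magnesium amides, which shields both carbonyl groups and blocks loss of either nitrogen from the aminal carbon, so its configuration is untouched.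

Step 5
Reactants: 10 tert-butyl N-[(3R)-5,6-dibromo-3-(1-hydroxycyclopropyl)-1-oxo-2,3-dihydro-1H-pyrrolo[1,2-c]imidazol-3-yl]carbamate; 11 bromomethyl acetate
Product: 12 [(3S)-5,6-dibromo-3-[(tert-butoxycarbonyl)amino]-3-(1-hydroxycyclopropyl)-1-oxo-1H-pyrrolo[1,2-c]imidazol-2(3H)-yl]methyl acetate
Conditions: Cs2CO3 (1.2 equiv), DMF, 0 °C
Reagents that add atoms: none
Why: N-alkylation of the lactam, whose N–H should be the most acidic proton (ahead of the carbamate N–H and the cyclopropanol O–H), with a reactive α-acyloxy halide; the descriptor changes from R to S only because the lactam nitrogen gains CIP priority.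

Step 6
Reactants: 12 [(3S)-5,6-dibromo-3-[(tert-butoxycarbonyl)amino]-3-(1-hydroxycyclopropyl)-1-oxo-1H-pyrrolo[1,2-c]imidazol-2(3H)-yl]methyl acetate
Product: 15 (S)-configured tricyclic Boc-amino ketone with ring C closed as a piperidin-3-one, via ethylzinc cyclopropoxide 13 (not isolated), via zinc homoenolate 14 (not isolated)
Conditions: Et2Zn (2.5 equiv), ClCH2CH2Cl, 0 °C; then Zn(OTf)2 (30 mol%), rt → 50 °C; aq. NH4Cl
Reagents that add atoms: none
Why: Proposed new method: diethylzinc converts the cyclopropanol into the ethylzinc alkoxide 13, which opens by strain-driven C–C cleavage to the β-zincio ketone 14, while Zn(OTf)2 abstracts acetate from the N-acetoxymethyl group to give an N-methylene N-acyliminium ion; the primary alkylzinc carbon then attacks the iminium carbon and forms the C–C bond that closes ring C. The closest known reactions are the intermolecular Mannich-type additions of zinc homoenolates (from cyclopropanols and dialkylzincs) to imine and iminium electrophiles, and Lewis-acid amidoalkylation of carbon nucleophiles by N-acyloxymethyl amides; their intramolecular combination on an N-acyliminium ion has not been shown. Ring C closes in a 6-endo-trig mode (both atoms of the C=N+ bond lie in the new ring), and because nucleophile and electrophile both hang from the quaternary aminal carbon no other ring size is accessible. No stereocentre is formed, and the aminal carbon takes no part in bond making or breaking, so it keeps its S configuration. The step needs C–C closure to outrun protonation of the homoenolate and ethyl transfer from zinc to the iminium ion; the excess diethylzinc removes the carbamate N–H as an internal proton source, and the tether makes the homoenolate the kinetically favoured nucleophile. O-capture of the iminium ion by the zinc alkoxide is reversible under the Lewis acid and should drain towards the irreversible C–C bond. Ionisation at the quaternary aminal carbon, which would trigger ring expansion of the cyclopropanol, should be much slower than loss of acetate from the unhindered N–CH2–OAc group.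

Step 7
Reactants: 15 (S)-configured tricyclic Boc-amino ketone
Product: 16 (S)-configured tricyclic α-amino ketone
Conditions: CF3CO2H/CH2Cl2 (1:4), 0 °C → rt; aq. NaHCO3; used without delay
Reagents that add atoms: none
Why: Acidolysis of the tert-butyl carbamate; the lactam nitrogen is now tertiary, so the amine cannot leave as a neutral acyl imine, and a cation at the aminal carbon is disfavoured by the adjacent ketone and the acylated nitrogen.

Step 8
Reactants: 16 (S)-configured tricyclic α-amino ketone; 17 cyanamide
Product: 19 target CNP0143627.2 with S triamino carbon and R carbinol carbon, via open guanidine ketone 18 (not isolated)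
Conditions: H2NCN (5 equiv), H2O/EtOH, pH 4.5 (HCl), 70 °C; then NaHCO3, reversed-phase chromatography
Reagents that add atoms: none
Why: Guanylation of an α-amino ketone with cyanamide followed by intramolecular hemiaminal formation (the opening stages of the classical 2-aminoimidazole synthesis, which stop here because the neighbouring carbon is quaternary and no aromatic ring can form); the five-membered guanidine ring can only span the two carbons cis on the piperidine, so the reversible closure should set the carbinol carbon as R.

## Compound list

1 | 4,5-dibromo-1H-pyrrole-2-carboxylic acid | OC(=O)c1cc(Br)c(Br)[nH]1 | starting material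
2 | 4,5-dibromo-1H-pyrrole-2-carbonyl chloride (not isolated) | O=C(Cl)c1cc(Br)c(Br)[nH]1 | intermediate
3 | 4,5-dibromo-1H-pyrrole-2-carboxamide | NC(=O)c1cc(Br)c(Br)[nH]1 | intermediate
4 | ethyl chlorooxoacetate (ethyl oxalyl chloride) | CCOC(=O)C(=O)Cl | starting material
5 | ethyl 2-(2,3-dibromo-5-carbamoyl-1H-pyrrol-1-yl)-2-oxoacetate (not isolated) | CCOC(=O)C(=O)n1c(Br)c(Br)cc1C(N)=O | intermediate
6 | ethyl 5,6-dibromo-3-hydroxy-1-oxo-2,3-dihydro-1H-pyrrolo[1,2-c]imidazole-3-carboxylate, racemic (not isolated) | CCOC(=O)C1(O)NC(=O)c2cc(Br)c(Br)n12 | intermediate
7 | ethyl 5,6-dibromo-1-oxo-1H-pyrrolo[1,2-c]imidazole-3-carboxylate (cyclic N-acyl ketimine) | CCOC(=O)C1=NC(=O)c2cc(Br)c(Br)n12 | intermediate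
8 | tert-butyl carbamate | CC(C)(C)OC(N)=O | starting material
9 | ethyl (3R)-5,6-dibromo-3-[(tert-butoxycarbonyl)amino]-1-oxo-2,3-dihydro-1H-pyrrolo[1,2-c]imidazole-3-carboxylate | CCOC(=O)[C@]1(NC(=O)OC(C)(C)C)NC(=O)c2cc(Br)c(Br)n12 | intermediate
10 | tert-butyl N-[(3R)-5,6-dibromo-3-(1-hydroxycyclopropyl)-1-oxo-2,3-dihydro-1H-pyrrolo[1,2-c]imidazol-3-yl]carbamate | OC1(CC1)[C@]2(NC(=O)OC(C)(C)C)NC(=O)c3cc(Br)c(Br)n23 | intermediate
11 | bromomethyl acetate | CC(=O)OCBr | starting material
12 | [(3S)-5,6-dibromo-3-[(tert-butoxycarbonyl)amino]-3-(1-hydroxycyclopropyl)-1-oxo-1H-pyrrolo[1,2-c]imidazol-2(3H)-yl]methyl acetate | CC(=O)OCN1C(=O)c2cc(Br)c(Br)n2[C@]1(NC(=O)OC(C)(C)C)C3(O)CC3 | intermediate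
13 | ethylzinc cyclopropoxide of 12 (O–ZnEt in place of O–H; not isolated) | CC(=O)OCN1C(=O)c2cc(Br)c(Br)n2[C@]1(NC(=O)OC(C)(C)C)C3(O[Zn]CC)CC3 | intermediate
14 | zinc homoenolate: the 3-[3-(ethylzincio)propanoyl] ketone derived from 13, N-acetoxymethyl group still in place (not isolated) | CC(=O)OCN1C(=O)c2cc(Br)c(Br)n2[C@]1(NC(=O)OC(C)(C)C)C(=O)CC[Zn]CC | intermediate
15 | Boc-protected tricyclic α-amino ketone: 5,6-dibromo-2,3-dihydro-1H-pyrrolo[1,2-c]imidazol-1-one whose N2 and C3 are bridged by N–CH2CH2CH2–C(=O)–C3 (piperidin-3-one, ring C); C3 is S and bears NHBoc | O=C1CCCN2C(=O)c3cc(Br)c(Br)n3[C@@]21NC(=O)OC(C)(C)C | intermediate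
16 | tricyclic α-amino ketone: as 15 with a free NH2 on the S aminal carbon | O=C1CCCN2C(=O)c3cc(Br)c(Br)n3[C@@]21N | intermediate
17 | cyanamide | NC#N | starting material
18 | open guanidine ketone: as 16 with NH–C(=NH)NH2 on the S aminal carbon (not isolated) | O=C1CCCN2C(=O)c3cc(Br)c(Br)n3[C@@]21NC(N)=N | intermediate
19 | CNP0143627.2: tetracycle in which the ketone carbon of 18 has become the R carbinol carbon (OH) of a cis-fused 2-aminoimidazoline; triamino carbon S | NC1=N[C@@]2(O)CCCN3C(=O)c4cc(Br)c(Br)n4[C@@]32N1 | target

## Step count and least certain steps

Total: 8 steps. Longest linear sequence: 8 steps (1 → 19); 4, 8, 11 and 17 are purchased.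

**Step 6 (key step; the only step beyond known chemistry).**
- What may go wrong: the zinc cyclopropoxide opens too slowly. The iminium ion is then consumed by ethyl transfer from zinc or held back by reversible O-capture, or the homoenolate is protonated before it closes the ring. The ring-opened form is a minor, weakly nucleophilic equilibrium partner.
- Fallback with known reactions, from 10 back to 15: the lactam nitrogen of 10 is alkylated with allyl bromide (Cs2CO3, DMF) to the N-allyl cyclopropanol F1. Pd(OAc)2 with pyridine under O2 (divalent palladium; ring opening, then β-hydride elimination) converts the cyclopropanol into the vinyl ketone F2. Ring-closing metathesis with the second-generation Grubbs catalyst closes ring C as the cyclic enone F3. Hydrogenation of the enone C=C with H2 and RhCl(PPh3)3, which leaves the C–Br bonds, gives 15.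

**Step 4.**
- What may go wrong: halogen–magnesium exchange or titanium-mediated reduction at the C–Br bonds, and slow insertion at the crowded, doubly N-metallated ester.
- Fallback, bromination moved behind ring C, from 4 back to 15: 4 is condensed as in step 2 with bromine-free 1H-pyrrole-2-carboxamide F4 to the ketimine F5. Steps 3 to 6 then give in turn the aminal ester F6, the cyclopropanol F7, the N-acetoxymethyl lactam F8 and the tricyclic Boc-amino ketone F9. NBS (2 equiv, THF, 0 °C) brominates the two pyrrole positions remote from the acyl group, the usual pattern for 2-acylpyrroles, and the route is rejoined at 15.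

**Step 3.**
- What may go wrong: poor facial discrimination on a small flat ketimine, or erosion of enantiopurity through acid-catalysed reversal of the addition.
- Fallback, from 7 back to 9: 7 and 8 are combined under an achiral acid (diphenyl phosphate) to the racemic aminal ester F10, which is resolved by preparative chromatography on a chiral stationary phase to give 9.

**Step 2.**
- What may go wrong: ring closure through the ester carbonyl to a six-membered imide under basic conditions, dehydration of the primary amide before it has cyclised, or rehydration of the ketimine on handling.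
- Fallback, from 3 back to 7: 3 is condensed with ethyl glyoxylate (TsOH cat., toluene, removal of water) to the racemic C3–H aminal F11 by amidoalkylation at the pyrrole nitrogen. tert-Butyl hypochlorite gives the N-chloro lactam F12, and DBU eliminates HCl to give 7.

**Step 5.**
- What may go wrong: O- instead of N-alkylation at the hindered lactam, or acetyl transfer from the reagent.
- Fallback, from 10 back to 12: aqueous formaldehyde with catalytic K2CO3 adds reversibly, hence under thermodynamic N-selectivity, to give the N-hydroxymethyl lactam F13. Ac2O/pyridine at 0 °C acetylates the primary hydroxyl in preference to the tertiary cyclopropanol and gives 12.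

**Step 8.**
- What may go wrong: slow guanylation because the amine on a carbon bearing two further nitrogens and a ketone is weakly nucleophilic, so self-condensation of the amino ketone or oligomerisation of cyanamide can compete.
- Fallback, from 16 back to 19: 16 is treated with N,N′-di-Boc-N″-triflylguanidine (Et3N, CH2Cl2), a reagent that guanylates weakly nucleophilic amines, to give the di-Boc guanidine F14. CF3CO2H removes both carbamates, and the free guanidine closes onto the ketone to give 19.

## Further compounds

F1 | step 6 | tert-butyl N-[(3S)-2-allyl-5,6-dibromo-3-(1-hydroxycyclopropyl)-1-oxo-2,3-dihydro-1H-pyrrolo[1,2-c]imidazol-3-yl]carbamate | C=CCN1C(=O)c2cc(Br)c(Br)n2[C@]1(NC(=O)OC(C)(C)C)C3(O)CC3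
F2 | step 6 | tert-butyl N-[(3S)-3-acryloyl-2-allyl-5,6-dibromo-1-oxo-2,3-dihydro-1H-pyrrolo[1,2-c]imidazol-3-yl]carbamate | C=CCN1C(=O)c2cc(Br)c(Br)n2[C@]1(NC(=O)OC(C)(C)C)C(=O)C=C
F3 | step 6 | (S)-configured tricyclic Boc-amino enone (15 with a C=C between the two carbons next to the ketone CH2 position, i.e. C(=O)–CH=CH–CH2–N) | O=C1C=CCN2C(=O)c3cc(Br)c(Br)n3[C@@]21NC(=O)OC(C)(C)C
F4 | step 4 | 1H-pyrrole-2-carboxamide | NC(=O)c1ccc[nH]1
F5 | step 4 | bromine-free analogue of 7 (ethyl 1-oxo-1H-pyrrolo[1,2-c]imidazole-3-carboxylate) | CCOC(=O)C1=NC(=O)c2cccn12
F6 | step 4 | bromine-free analogue of 9 | CCOC(=O)[C@]1(NC(=O)OC(C)(C)C)NC(=O)c2cccn12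
F7 | step 4 | bromine-free analogue of 10 | OC1(CC1)[C@]2(NC(=O)OC(C)(C)C)NC(=O)c3cccn23
F8 | step 4 | bromine-free analogue of 12 | CC(=O)OCN1C(=O)c2cccn2[C@]1(NC(=O)OC(C)(C)C)C3(O)CC3
F9 | step 4 | bromine-free analogue of 15 | O=C1CCCN2C(=O)c3cccn3[C@@]21NC(=O)OC(C)(C)C
F10 | step 3 | racemic ethyl 5,6-dibromo-3-[(tert-butoxycarbonyl)amino]-1-oxo-2,3-dihydro-1H-pyrrolo[1,2-c]imidazole-3-carboxylate | CCOC(=O)C1(NC(=O)OC(C)(C)C)NC(=O)c2cc(Br)c(Br)n12
F11 | step 2 | racemic ethyl 5,6-dibromo-1-oxo-2,3-dihydro-1H-pyrrolo[1,2-c]imidazole-3-carboxylate | CCOC(=O)C1NC(=O)c2cc(Br)c(Br)n12
F12 | step 2 | racemic ethyl 5,6-dibromo-2-chloro-1-oxo-2,3-dihydro-1H-pyrrolo[1,2-c]imidazole-3-carboxylate | CCOC(=O)C1N(Cl)C(=O)c2cc(Br)c(Br)n12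
F13 | step 5 | tert-butyl N-[(3S)-5,6-dibromo-3-(1-hydroxycyclopropyl)-2-(hydroxymethyl)-1-oxo-2,3-dihydro-1H-pyrrolo[1,2-c]imidazol-3-yl]carbamate | OCN1C(=O)c2cc(Br)c(Br)n2[C@]1(NC(=O)OC(C)(C)C)C3(O)CC3
F14 | step 8 | N,N′-di-Boc guanidine of 16 (S aminal carbon bearing NH–C(=NBoc)NHBoc) | O=C1CCCN2C(=O)c3cc(Br)c(Br)n3[C@@]21NC(=NC(=O)OC(C)(C)C)NC(=O)OC(C)(C)C
A1 | alternative 1 | target carrying a methyl ester on the ring-C carbon next to the lactam nitrogen | NC1=N[C@@]2(O)CC[C@@H](C(=O)OC)N3C(=O)c4cc(Br)c(Br)n4[C@@]32N1
A2 | alternative 1 | methyl (2S)-2-[(4,5-dibromo-1H-pyrrole-2-carbonyl)amino]-5-oxo-6,6,6-tris(methylsulfanyl)hexanoate | COC(=O)[C@H](CCC(=O)C(SC)(SC)SC)NC(=O)c1cc(Br)c(Br)[nH]1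
A3 | alternative 1 | guanidine | NC(N)=N
A4 | alternative 2 | oxazolidinone-bridged tetracycle | O=C1O[C@H]2CCCN3C(=O)c4cc(Br)c(Br)n4[C@@]32N1
A5 | alternative 2 | tricyclic aminal C–H compound with a primary carbamate on the neighbouring ring-C carbinol | NC(=O)O[C@H]1CCCN2C(=O)c3cc(Br)c(Br)n3[C@@H]21
A6 | alternative 3 | tricyclic hydroxy enone with phthalimido group (hemiaminal carbon as both epimers) | O=C1C=CC(O)N2C(=O)c3cc(Br)c(Br)n3[C@@]21N1C(=O)c2ccccc2C1=O
A7 | alternative 3 | 5,6-dibromo-3-(furan-2-yl)-3-phthalimido-2,3-dihydro-1H-pyrrolo[1,2-c]imidazol-1-one | N1C(=O)c2cc(Br)c(Br)n2[C@]1(N3C(=O)c4ccccc4C3=O)c5ccco5
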